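## The problem

The target 29 is an eremophilane-type ester built on two six-membered carbocycles, ring A (C1–C5, C10) and ring B (C5–C10), fused through the quaternary carbon C5 and the sp2 carbon C10; eremophilane numbering is used for every intermediate below. Its core is a cross-conjugated trienone: the C8 ketone is flanked by the C7 isopropylidene group on one side and by the C9=C10–C1=C2 diene, which runs through the ring fusion, on the other. Ring A carries three contiguous stereocentres, C3 (acyloxy, S), C4 (methyl, R) and C5 (methyl, R), all on one face; a fourth, C6′ (S) in the dienoyl chain, is too remote to be controlled from the core and must come from the chiral pool. C3 and C4 can be set together in an acyclic addition, and C4 can then direct the quaternary centre C5 if both sit in a small ring; C5 bears no hydrogen, so an error there cannot be corrected. The trienone is enolisable at C6 and, vinylogously, at C3, the C3 ester is allylic, the isopropylidene can leave conjugation and the (E,E)-dienoate can isomerise, so the end game must avoid strong base, strong acid and nucleophilic metals. The enabling feature is that the C9=C10 and C1=C2 alkenes meet at the C10–C1 single bond: a 1,3-diene across the ring fusion is what an alkyne (C10≡C1) leaves behind when a metal carbene is relayed through it from an alkene at C9 to an alkene at C2, so both rings can be closed in one operation from an open chain that already holds C3, C4 and C5.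

## Retrosynthesis

The C3–O acyl bond is cut first, giving alcohol 22 and acid 28. Esterification last keeps the base-sensitive dienoate away from every organometallic and hydride step. Acid 28 follows from ester 27, made by vinylogous olefination of aldehyde 24 with phosphonate 25; 24 is the oxidation product of commercial alcohol 23, which supplies C6′. The forward reaction only has to acylate a hindered allylic alcohol without touching the trienone.

Alcohol 22 is traced through silyl ether 21 to dienol 20 by functional-group changes only. Holding C8 as a carbinol and C3 as a silyl ether during ring formation keeps a Michael acceptor away from the carbene catalyst and lets the two oxygens be told apart. The forward steps are a selective oxidation of a doubly allylic alcohol and a non-basic desilylation.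

Dienol 20 is cut at both ring alkenes, C9=C10 and C1=C2, which opens rings B and A together and gives the acyclic dienyne 19. Neighbouring cuts (an aldol or annulation closure of ring B onto a finished ring A, or a cycloaddition for ring A) make one ring each and leave the diene or the C3 oxygen to be installed later. The precursor 19 has no ring, and its stereocentres lie on an open chain. The forward cascade must start at C9 and not at C2. This is secured by the free allylic hydroxyl at C8 and by carrying the C2 alkene as an (E)-propenyl group next to the bulky silyl ether; its extra methyl leaves as propene. The tetrasubstituted isopropylidene must stay inert, and both C8 epimers converge.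

Dienyne 19 is cut at C8–C9 to enal 18 and a vinyl nucleophile. Enal 18 comes from hydroxy enal 17 by silylation, and 17 from diol 16 by oxidation of its primary allylic alcohol. Adding the vinyl group last means the reactive C9 alkene exists only in the metathesis substrate. The forward steps need a primary-selective oxidation and a 1,2-addition to a hindered enal.

The alkyne of 16 is cut at C10≡C1 by one-carbon homologation of lactol 15, the reduction product of lactone ester 14. This reveals why the chain is carried as a γ-lactone: the C3 oxygen and C10 are tied into a five-membered ring, which turns the acyclic 1,2-relationship C4/C5 into a ring problem. One hydride reagent must stop at the lactol while taking the side-chain ester to the alcohol.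

Lactone 14 is cut at C5–C6 to the enolate of lactone 8 and allylic bromide 12, and 8 at C5–C14 to lactone 6 and iodomethane. The order matters: the second electrophile enters anti to the C4 methyl, so the methyl goes in first and the larger chain second. Bromide 12 brings C6–C8 and the isopropylidene in one piece and comes from malonate 9 through half-acid 10 and alcohol 11.

Lactone 6 is opened to diol 5, the hydration product of dienol 3, which is cut at C3–C4 to (E)-but-2-enal 1 and crotylboronate 2. A crotylboration sets the anti C3/C4 pair in one step from two four-carbon pieces, where an aldol route would need redox corrections. The propenyl group of 1 becomes the terminating alkene of the key step and, being 1,2-disubstituted, is not touched when the terminal vinyl group is hydroborated.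

## Roads not taken

Alternative 1: The cut is the C5–C6 bond, made while the C3–C8 bond of a bridged precursor breaks. The potassium alkoxide of the vinyl bicyclo[2.2.2]octenol A1 would undergo an anionic oxy-Cope rearrangement to a cis-fused enolate, trapped as silyl enol ether A2.
- Merits: the rearrangement is strongly accelerated and stereospecific, it creates the quaternary C5 and ring B in one step from a rigid precursor, and the enol ether marks C7 for later attachment of the isopropylidene carbons.
- Weak points: A2 is cis-fused with a hydrogen on C10 and a saturated C1–C2 unit, whereas the target needs C10 sp2 and both ring alkenes. The C3 oxygen is absent; hydration of the C3=C4 alkene from the face away from the angular methyl would place it trans to the methyl groups and call for an inversion. A1 would also have to be made as a single enantiomer.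
- Comparison: as a single step the oxy-Cope is more dependable than a metathesis cascade and fixes C5 without relying on substrate-controlled alkylation (step 8 here). The chosen plan sets against this that both ring alkenes and the C3 and C8 oxygens are in place after the key step, leaving three steps where this route would need about ten.

Alternative 2: The cuts are C3–C4 and C5–C10 of ring A. Tiglaldehyde A3 and the (E,E)-bis(silyloxy)diene A4 would combine under a chiral cationic oxazaborolidine Lewis acid to give the endo aldehyde A5.
- Merits: one catalytic enantioselective step sets C3, C4, C5 and the C1=C2 alkene, more stereocentres per step than anything in the chosen plan, which spends steps 1, 4 and 8 on the same centres.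
- Weak points: an α,β-disubstituted enal is a poor dienophile and the diene is hindered at both termini. In A5 the endo rule places the C3 oxygen trans to the two methyl groups, so an inversion is owed. The C3 and C10 silyl ethers are nearly equivalent although only one is to remain. Ring B must then be built from a neopentyl aldehyde carbon that has to end as the C6 methylene and be closed by condensation at C10, about seven further steps including the isopropylidene and the C8 ketone.
- Comparison: it is better in stereochemical economy; the chosen plan answers with a cascade that finishes both rings and the diene at once.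

Alternative 3: The cuts are C6–C7 and C5–C10 together with a methyl shift from C10 to C5. Aristolochene synthase, a class-one magnesium-dependent cyclase, would convert farnesyl diphosphate A6 into (+)-aristolochene A7.
- Merits: the whole carbon skeleton, C4 and C5 in the correct absolute configuration and the C9=C10 alkene arise in one enzymatic step; no chemical route matches this in step count to the skeleton.
- Weak points: A7 is a hydrocarbon. The C3 oxygen would have to be placed at an unactivated methylene, cis to the methyl groups, with no directing group. The C8 ketone would need an allylic oxidation competing with C1, the C1=C2 alkene a dehydrogenation, and the isopropenyl group an isomerisation. Access also depends on enzyme expression and handling of a volatile product.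
- Comparison: the chosen plan is much longer to the skeleton but places every oxygen by construction and needs no late C–H oxidation.

Key step: step 14

Remark: the C2 alkene is carried as an (E)-prop-1-enyl group instead of a vinyl group; its extra methyl leaves as propene in step 14, so the bonds formed and the product of the key step are unchanged.
Remark: centres that are later enolised, opened or oxidised (C3 of lactone 8, the anomeric carbon of 15, the carbinol carbon C8 in 19 and 20) are carried as mixtures and drawn without configuration; metal alkoxides, borates and aluminates that are only hydrolysed on work-up are not numbered.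
Remark: the Re-face preference of the (R)-configured phosphoric acid in step 1 is assigned by analogy with aromatic and α,β-unsaturated aldehydes; the configuration of 3 would be confirmed (Mosher esters) before scale-up and the enantiomeric catalyst used if required.

Step 1
Reactants: 1 (2E)-but-2-enal; 2 (E)-crotylboronic acid pinacol ester
Product: 3 (3R,4S,5E)-3-methylhepta-1,5-dien-4-ol
Conditions: (R)-3,3′-bis(2,4,6-triisopropylphenyl)-1,1′-binaphthyl-2,2′-diyl hydrogen phosphate (5 mol %), 4 Å molecular sieves, toluene, −30 °C; aqueous NaHCO3
Reagents that add atoms: none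
Why: Chiral phosphoric acid-catalysed crotylboration through a closed chair transition state: the (E)-boronate gives the anti C3/C4 pair, and the catalyst, hydrogen-bonded to a boronate oxygen and to the formyl hydrogen, should direct the crotyl group to the Re face of the aldehyde; only 1,2-addition is expected.

Step 2
Reactants: 3 (3R,4S,5E)-3-methylhepta-1,5-dien-4-ol
Product: 5 (3R,4R,5E)-3-methylhept-5-ene-1,4-diol, via alkylborane 4 (not isolated)
Conditions: 9-borabicyclo[3.3.1]nonane, THF, 0 °C to rt; then NaOH (aq), H2O2, 0 °C to rt
Reagents that add atoms: hydrogen peroxide, OO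
Why: Anti-Markovnikov hydroboration–oxidation; the bulky dialkylborane reacts far faster with the monosubstituted vinyl group than with the 1,2-disubstituted propenyl alkene next to the oxygenated carbon, and no stereocentre is touched.

Step 3
Reactants: 5 (3R,4R,5E)-3-methylhept-5-ene-1,4-diol
Product: 6 (4R,5R)-4-methyl-5-[(1E)-prop-1-en-1-yl]oxolan-2-one
Conditions: 2,2,6,6-tetramethylpiperidin-1-oxyl (10 mol %), PhI(OAc)2, CH2Cl2, rt
Reagents that add atoms: none
Why: Oxoammonium-mediated oxidative lactonisation of a 1,4-diol: the primary alcohol is oxidised first, the aldehyde is captured by the C3 hydroxyl as a five-membered lactol, and this is oxidised again; the anti C3/C4 pair becomes the trans-disubstituted lactone.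

Step 4
Reactants: 6 (4R,5R)-4-methyl-5-[(1E)-prop-1-en-1-yl]oxolan-2-one
Product: 8 (4R,5S)-3,4-dimethyl-5-[(1E)-prop-1-en-1-yl]oxolan-2-one (C3 epimers), via lithium enolate 7 (not isolated)
Conditions: LiN(i-Pr)2, THF, −78 °C; then MeI, −78 to −40 °C
Reagents that add atoms: iodomethane, CI
Why: Lithium enolate alkylation at the only acidic position; the new centre is re-enolised in step 8, so its configuration is immaterial.

Step 5
Reactants: 9 diethyl 2-(propan-2-ylidene)propanedioate
Product: 10 2-(ethoxycarbonyl)-3-methylbut-2-enoic acid
Conditions: KOH (1 equiv), EtOH, 0 °C to rt; then HCl (aq)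
Reagents that add atoms: potassium hydroxide, [K+].[OH-]
Why: Mono-saponification of a malonate; the first carboxylate formed deactivates the second ester towards hydroxide.

Step 6
Reactants: 10 2-(ethoxycarbonyl)-3-methylbut-2-enoic acid
Product: 11 ethyl 2-(hydroxymethyl)-3-methylbut-2-enoate
Conditions: BH3·SMe2, THF, 0 °C to rt; MeOH quench
Reagents that add atoms: none
Why: Borane reduces a carboxylic acid through its acyloxyborane much faster than an ester, and the tetrasubstituted electron-poor alkene is not hydroborated.

Step 7
Reactants: 11 ethyl 2-(hydroxymethyl)-3-methylbut-2-enoate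
Product: 12 ethyl 2-(bromomethyl)-3-methylbut-2-enoate
Conditions: PBr3, Et2O, 0 °C
Reagents that add atoms: phosphorus tribromide, BrP(Br)Br
Why: Conversion of a primary allylic alcohol into the bromide; the conjugated primary bromide is also the thermodynamically preferred allylic isomer.

Step 8
Reactants: 8 (4R,5S)-3,4-dimethyl-5-[(1E)-prop-1-en-1-yl]oxolan-2-one; 12 ethyl 2-(bromomethyl)-3-methylbut-2-enoate
Product: 14 ethyl 2-{[(3R,4R,5S)-3,4-dimethyl-2-oxo-5-[(1E)-prop-1-en-1-yl]oxolan-3-yl]methyl}-3-methylbut-2-enoate, via lithium enolate 13 (not isolated)
Conditions: LiN(i-Pr)2, THF, −78 °C; then 12, −78 to −30 °C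
Reagents that add atoms: none
Why: Alkylation of the fully substituted lactone enolate; as is general for trans-β,γ-disubstituted butyrolactone enolates, the electrophile enters anti to the adjacent C4 methyl, placing C6 trans and the C5 methyl cis to it (C5 R); substitution is direct because the far alkene carbon of 12 is fully substituted.

Step 9
Reactants: 14 lactone ester from step 8
Product: 15 (3R,4R,5S)-3-[2-(hydroxymethyl)-3-methylbut-2-en-1-yl]-3,4-dimethyl-5-[(1E)-prop-1-en-1-yl]oxolan-2-ol (anomers)
Conditions: i-Bu2AlH (4 equiv), CH2Cl2, −78 °C; aqueous potassium sodium tartrate (KNaC4H4O6); no contact with acid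
Reagents that add atoms: none
Why: At −78 °C the lactone stops at the stable tetrahedral aluminate (lactol after work-up), while the conjugated ester is taken through the enal to the allylic alcohol; only the anomeric centre is new.

Step 10
Reactants: 15 lactol from step 9
Product: 16 (4R,5R,6S,7E)-4-ethynyl-4,5-dimethyl-2-(propan-2-ylidene)non-7-ene-1,6-diol
Conditions: dimethyl (1-diazo-2-oxopropyl)phosphonate, K2CO3, MeOH, 0 °C to rt
Reagents that add atoms: dimethyl (1-diazo-2-oxopropyl)phosphonate, COP(=O)(OC)C(=[N+]=[N-])C(C)=O
Why: Seyferth–Gilbert homologation in its Ohira–Bestmann form on the open hydroxy-aldehyde tautomer of the lactol; the aldehyde carbon becomes C10, the new carbon C1, the C3 hydroxyl is set free, and the quaternary α-carbon cannot epimerise.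

Step 11
Reactants: 16 alkyne diol from step 10
Product: 17 (4R,5R,6S,7E)-4-ethynyl-6-hydroxy-4,5-dimethyl-2-(propan-2-ylidene)non-7-enal
Conditions: 2,2,6,6-tetramethylpiperidin-1-oxyl (10 mol %), PhI(OAc)2 (1.1 equiv), CH2Cl2, 0 °C to rt
Reagents that add atoms: none
Why: Oxoammonium oxidation is selective for the primary allylic alcohol over the hindered secondary one; the enal cannot be trapped as a small-ring lactol by the C3 hydroxyl, so there is no over-oxidation.

Step 12
Reactants: 17 hydroxy enal from step 11
Product: 18 (4R,5R,6S,7E)-6-[(tert-butyldimethylsilyl)oxy]-4-ethynyl-4,5-dimethyl-2-(propan-2-ylidene)non-7-enal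
Conditions: t-BuMe2SiOTf, 2,6-lutidine, CH2Cl2, −78 °C
Reagents that add atoms: tert-butyldimethylsilyl trifluoromethanesulfonate, CC(C)(C)[Si](C)(C)OS(=O)(=O)C(F)(F)F
Why: Silylation of a hindered secondary alcohol with the silyl triflate and a non-nucleophilic base; at −78 °C the enal is not converted into a dienol ether.

Step 13
Reactants: 18 silyl ether enal from step 12
Product: 19 (6R,7R,8S,9E)-8-[(tert-butyldimethylsilyl)oxy]-6-ethynyl-6,7-dimethyl-4-(propan-2-ylidene)undeca-1,9-dien-3-ol (C3 epimers)
Conditions: CH2=CHMgBr, THF, −78 °C; NH4Cl (aq)
Reagents that add atoms: vinylmagnesium bromide, C=C[Mg]Br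
Why: Grignard 1,2-addition to the enal, whose fully substituted β-carbon excludes conjugate addition; the new carbinol centre (C8) is oxidised in step 15, so both epimers are used.

Step 14
Reactants: 19 dienyne from step 13
Product: 20 (4aR,5R,6S)-6-[(tert-butyldimethylsilyl)oxy]-4a,5-dimethyl-3-(propan-2-ylidene)-2,3,4,4a,5,6-hexahydronaphthalen-2-ol (C2 epimers)
Conditions: second-generation Grubbs catalyst RuCl2(=CHPh)(PCy3)(H2IMes) (5–10 mol %), CH2Cl2 (0.005 M), 40 °C, argon
Reagents that add atoms: none
Why: Tandem ring-closing dienyne metathesis, the known cascade route to fused bicyclic 1,3-dienes. The ruthenium carbene exchanges onto the C9 vinyl group, the only monosubstituted alkene in 19 and one activated by the free allylic hydroxyl at C8; the C2 alkene is 1,2-disubstituted and flanked by the silyl ether and the C4 branch, so loading there, which would lead to a five–seven ring system, is disfavoured. Ring B closes by 6-exo addition of the C9 alkylidene to the internal alkyne carbon C10 (enyne metathesis), giving C9=C10 and a vinylcarbene at C1. Ring A closes by six-membered ring-closing metathesis of that carbene onto the propenyl group, giving C1=C2 and an ethylidene carrier that leaves as propene in the next turnover. No stereocentre is formed: C3, C4 and C5 are spectators and the undefined carbinol centre is erased in step 15. The tetrasubstituted isopropylidene alkene and the silyl ether are inert, and high dilution suppresses cross-metathesis and alkyne oligomerisation.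

Step 15
Reactants: 20 bicyclic dienol from step 14
Product: 21 (4aR,5R,6S)-6-[(tert-butyldimethylsilyl)oxy]-4a,5-dimethyl-3-(propan-2-ylidene)-4,4a,5,6-tetrahydronaphthalen-2(3H)-one
Conditions: MnO2 (excess), CH2Cl2, rt
Reagents that add atoms: none
Why: Surface oxidation of a doubly allylic alcohol by MnO2 under neutral conditions; both carbinol epimers give the same cross-conjugated trienone.

Step 16
Reactants: 21 silyl trienone from step 15
Product: 22 (4aR,5R,6S)-6-hydroxy-4a,5-dimethyl-3-(propan-2-ylidene)-4,4a,5,6-tetrahydronaphthalen-2(3H)-one
Conditions: HF·pyridine, THF/pyridine, 0 °C to rt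
Reagents that add atoms: none
Why: Fluoride cleavage of the Si–O bond in a buffered, non-basic medium, so that the trienone is not enolised towards C3 or C6; ionisation at C3 is disfavoured because the cation would be conjugated to the electron-poor dienone.

Step 17
Reactants: 23 (2S)-2-methylbutan-1-ol
Product: 24 (2S)-2-methylbutanal
Conditions: 2,2,6,6-tetramethylpiperidin-1-oxyl (5 mol %), PhI(OAc)2, CH2Cl2, 0 °C to rt; washed and dried solution used directly
Reagents that add atoms: none
Why: Oxoammonium oxidation of a primary alcohol without a base strong enough to racemise the α-stereocentre; the volatile aldehyde is kept in solution.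

Step 18
Reactants: 24 (2S)-2-methylbutanal; 25 ethyl (2E)-4-(diethoxyphosphoryl)but-2-enoate
Product: 27 ethyl (2E,4E,6S)-6-methylocta-2,4-dienoate, via lithiated phosphonate 26 (not isolated)
Conditions: LiN(SiMe3)2, THF, −78 °C; then 24, −78 to 0 °C
Reagents that add atoms: none
Why: Vinylogous Horner–Wadsworth–Emmons olefination; the stabilised anion gives the new (4E) alkene, the (2E) alkene comes with the reagent, and C6 is not touched.

Step 19
Reactants: 27 ethyl (2E,4E,6S)-6-methylocta-2,4-dienoate
Product: 28 (2E,4E,6S)-6-methylocta-2,4-dienoic acid
Conditions: LiOH, THF/MeOH/H2O, rt; then HCl (aq) to pH 3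
Reagents that add atoms: lithium hydroxide, [Li+].[OH-]
Why: Ester hydrolysis under mild conditions that leave the dienoate geometry and the remote stereocentre intact.

Step 20
Reactants: 22 hydroxy trienone from step 16; 28 (2E,4E,6S)-6-methylocta-2,4-dienoic acid
Product: 29 (4aR,5R,6S)-4a,5-dimethyl-2-oxo-3-(propan-2-ylidene)-2,3,4,4a,5,6-hexahydronaphthalen-6-yl (2E,4E,6S)-6-methylocta-2,4-dienoate
Conditions: N,N′-dicyclohexylcarbodiimide, 4-(dimethylamino)pyridine (10 mol %), CH2Cl2, 0 °C to rt
Reagents that add atoms: none
Why: Steglich esterification; acyl transfer to oxygen retains the C3 configuration, and the weakly basic medium spares the trienone and the dienoate.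

Compound list

1 | (2E)-but-2-enal | C/C=C/C=O | starting material
2 | (E)-crotylboronic acid pinacol ester, 2-[(2E)-but-2-en-1-yl]-4,4,5,5-tetramethyl-1,3,2-dioxaborolane | C/C=C/CB1OC(C)(C)C(C)(C)O1 | starting material
3 | (3R,4S,5E)-3-methylhepta-1,5-dien-4-ol | C/C=C/[C@H](O)[C@H](C)C=C | intermediate
4 | 9-[(3R,4R,5E)-4-hydroxy-3-methylhept-5-en-1-yl]-9-borabicyclo[3.3.1]nonane | C/C=C/[C@H](O)[C@H](C)CCB1C2CCCC1CCC2 | intermediate (not isolated)
5 | (3R,4R,5E)-3-methylhept-5-ene-1,4-diol | C/C=C/[C@H](O)[C@H](C)CCO | intermediate
6 | (4R,5R)-4-methyl-5-[(1E)-prop-1-en-1-yl]oxolan-2-one | O=C1O[C@@H](/C=C/C)[C@H](C)C1 | intermediate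
7 | lithium enolate of 6 (O-lithio ketene acetal, ring stereocentres unchanged) | [Li]OC1=C[C@@H](C)[C@H](/C=C/C)O1 | intermediate (not isolated)
8 | (4R,5S)-3,4-dimethyl-5-[(1E)-prop-1-en-1-yl]oxolan-2-one (C3 epimers) | O=C1O[C@@H](/C=C/C)[C@H](C)C1C | intermediate
9 | diethyl 2-(propan-2-ylidene)propanedioate | CCOC(=O)C(=C(C)C)C(=O)OCC | starting material
10 | 2-(ethoxycarbonyl)-3-methylbut-2-enoic acid | CCOC(=O)C(=C(C)C)C(=O)O | intermediate
11 | ethyl 2-(hydroxymethyl)-3-methylbut-2-enoate | CCOC(=O)C(CO)=C(C)C | intermediate
12 | ethyl 2-(bromomethyl)-3-methylbut-2-enoate | CCOC(=O)C(CBr)=C(C)C | intermediate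
13 | lithium enolate of 8 (O-lithio ketene acetal, ring stereocentres unchanged) | [Li]OC1=C(C)[C@@H](C)[C@H](/C=C/C)O1 | intermediate (not isolated)
14 | ethyl 2-{[(3R,4R,5S)-3,4-dimethyl-2-oxo-5-[(1E)-prop-1-en-1-yl]oxolan-3-yl]methyl}-3-methylbut-2-enoate | O=C1O[C@@H](/C=C/C)[C@H](C)[C@@]1(C)CC(=C(C)C)C(=O)OCC | intermediate
15 | (3R,4R,5S)-3-[2-(hydroxymethyl)-3-methylbut-2-en-1-yl]-3,4-dimethyl-5-[(1E)-prop-1-en-1-yl]oxolan-2-ol (anomers) | OC1O[C@@H](/C=C/C)[C@H](C)[C@@]1(C)CC(CO)=C(C)C | intermediate
16 | (4R,5R,6S,7E)-4-ethynyl-4,5-dimethyl-2-(propan-2-ylidene)non-7-ene-1,6-diol | C#C[C@](C)(CC(CO)=C(C)C)[C@@H](C)[C@@H](O)/C=C/C | intermediate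
17 | (4R,5R,6S,7E)-4-ethynyl-6-hydroxy-4,5-dimethyl-2-(propan-2-ylidene)non-7-enal | C#C[C@](C)(CC(C=O)=C(C)C)[C@@H](C)[C@@H](O)/C=C/C | intermediate
18 | (4R,5R,6S,7E)-6-[(tert-butyldimethylsilyl)oxy]-4-ethynyl-4,5-dimethyl-2-(propan-2-ylidene)non-7-enal | C#C[C@](C)(CC(C=O)=C(C)C)[C@@H](C)[C@@H](O[Si](C)(C)C(C)(C)C)/C=C/C | intermediate
19 | (6R,7R,8S,9E)-8-[(tert-butyldimethylsilyl)oxy]-6-ethynyl-6,7-dimethyl-4-(propan-2-ylidene)undeca-1,9-dien-3-ol (C3 epimers) | C#C[C@](C)(CC(=C(C)C)C(O)C=C)[C@@H](C)[C@@H](O[Si](C)(C)C(C)(C)C)/C=C/C | intermediate
20 | (4aR,5R,6S)-6-[(tert-butyldimethylsilyl)oxy]-4a,5-dimethyl-3-(propan-2-ylidene)-2,3,4,4a,5,6-hexahydronaphthalen-2-ol (C2 epimers) | CC(C)(C)[Si](C)(C)O[C@H]1C=CC2=CC(O)C(=C(C)C)C[C@]2(C)[C@H]1C | intermediate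
21 | (4aR,5R,6S)-6-[(tert-butyldimethylsilyl)oxy]-4a,5-dimethyl-3-(propan-2-ylidene)-4,4a,5,6-tetrahydronaphthalen-2(3H)-one | CC(C)(C)[Si](C)(C)O[C@H]1C=CC2=CC(=O)C(=C(C)C)C[C@]2(C)[C@H]1C | intermediate
22 | (4aR,5R,6S)-6-hydroxy-4a,5-dimethyl-3-(propan-2-ylidene)-4,4a,5,6-tetrahydronaphthalen-2(3H)-one | O[C@H]1C=CC2=CC(=O)C(=C(C)C)C[C@]2(C)[C@H]1C | intermediate
23 | (2S)-2-methylbutan-1-ol | CC[C@H](C)CO | starting material
24 | (2S)-2-methylbutanal | CC[C@H](C)C=O | intermediate
25 | ethyl (2E)-4-(diethoxyphosphoryl)but-2-enoate | CCOC(=O)/C=C/CP(=O)(OCC)OCC | starting material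
26 | lithium salt of 25 (anion at the carbon next to phosphorus) | [Li+].CCOC(=O)/C=C/[CH-]P(=O)(OCC)OCC | intermediate (not isolated)
27 | ethyl (2E,4E,6S)-6-methylocta-2,4-dienoate | CC[C@H](C)/C=C/C=C/C(=O)OCC | intermediate
28 | (2E,4E,6S)-6-methylocta-2,4-dienoic acid | CC[C@H](C)/C=C/C=C/C(=O)O | intermediate
29 | (4aR,5R,6S)-4a,5-dimethyl-2-oxo-3-(propan-2-ylidene)-2,3,4,4a,5,6-hexahydronaphthalen-6-yl (2E,4E,6S)-6-methylocta-2,4-dienoate (CNP0215744.1) | CC[C@H](C)/C=C/C=C/C(=O)O[C@H]1C=CC2=CC(=O)C(=C(C)C)C[C@]2(C)[C@H]1C | target

Total step count: 20. Longest linear sequence: 14 steps (steps 1–4, 8–16 and 20, from 1 to 29).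

Least certain steps

Step 14 (key step). The most likely failure is loss of the intended order of events. Loading of the carbene onto the alkyne, or intermolecular capture of the C1 vinylcarbene, would lead to monocyclic trienes or oligomers, and ruthenium hydride from catalyst decay could isomerise the free allylic alcohol. The fallback separates the two ring closures. Starting from 19, enyne ring closure alone under ethylene (1 atm, same catalyst) should stop at the ring B triene (4R)-3-ethenyl-4-methyl-4-[(2R,3S,4E)-3-[(tert-butyldimethylsilyl)oxy]hex-4-en-2-yl]-6-(propan-2-ylidene)cyclohex-2-en-1-ol F1, because ethylene turns over the C1 carbene. F1 is then closed onto the propenyl group in a separate diene ring-closing metathesis with second-generation Hoveyda–Grubbs catalyst RuCl2(=CH-C6H4-2-O-i-Pr)(H2IMes), which returns the route to 20.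

Step 1. The risk is weak facial discrimination by the catalyst for a small linear enal, together with an uncatalysed background addition, both of which would lower the enantiomeric purity of every later compound. The fallback is reagent control. Starting from 1, the borane (E)-but-2-en-1-ylbis(isopinocampheyl)borane F2 is generated from (E)-but-2-ene, KOt-Bu and n-BuLi, the B-methoxydiisopinocampheylborane derived from (−)-α-pinene, and BF3·OEt2. It is added to 1 at −78 °C and the adduct is worked up with NaOH/H2O2, returning the route to 3.

Step 8. The risk is incomplete facial selectivity at the quaternary centre, because the bulky bromide must approach the face that also carries the propenyl group. Proton transfer from the acidic methyl groups of 12 to the hindered enolate is a second risk. The fallback changes the bond construction. Starting from 8, its enolate 13 is added in a conjugate sense to ethyl acrylate, whose unsubstituted terminus is the smallest possible electrophile, giving ethyl 3-[(3R,4R,5S)-3,4-dimethyl-2-oxo-5-[(1E)-prop-1-en-1-yl]oxolan-3-yl]propanoate F3. The ester of F3 is the only enolisable site; it is deprotonated with LiN(i-Pr)2 and added to acetone to give ethyl 2-{[(3R,4R,5S)-3,4-dimethyl-2-oxo-5-[(1E)-prop-1-en-1-yl]oxolan-3-yl]methyl}-3-hydroxy-3-methylbutanoate F4. Dehydration (Burgess reagent, then 1,8-diazabicyclo[5.4.0]undec-7-ene to bring the alkene into conjugation) returns the route to 14.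

Step 10. The risk is slow homologation, because the lactol with its quaternary neighbour stays largely ring-closed; on any acidic contact it can also be trapped by the primary hydroxyl as a bicyclic acetal. The fallback is a Wittig-type two-stage route. Starting from 15, reaction with Ph3P=CBr2 (from CBr4 and PPh3) gives (4R,5R,6S,7E)-4-(2,2-dibromoethenyl)-4,5-dimethyl-2-(propan-2-ylidene)non-7-ene-1,6-diol F5. Treatment with excess n-BuLi (THF, −78 °C) followed by aqueous quench converts F5 into the alkyne and returns the route to 16.

Step 20. The risk is slow acylation of the hindered allylic C3 hydroxyl, which would leave time for rearrangement of the activated acid to an N-acylurea and for base-mediated isomerisation of the dienoyl unit. The fallback builds the dienoate on the core. Starting from 22, acylation with the small (diethoxyphosphoryl)acetic acid (same carbodiimide conditions) gives (4aR,5R,6S)-4a,5-dimethyl-2-oxo-3-(propan-2-ylidene)-2,3,4,4a,5,6-hexahydronaphthalen-6-yl 2-(diethoxyphosphoryl)acetate F6. Aldehyde 24 is extended with Ph3P=CHCHO to (2E,4S)-4-methylhex-2-enal F7. Horner–Wadsworth–Emmons coupling of F6 with F7 (LiCl, 1,8-diazabicyclo[5.4.0]undec-7-ene, MeCN) forms the (2E,4E)-dienoate directly and returns the route to 29.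

Further compounds

F1 | step 14 | (4R)-3-ethenyl-4-methyl-4-[(2R,3S,4E)-3-[(tert-butyldimethylsilyl)oxy]hex-4-en-2-yl]-6-(propan-2-ylidene)cyclohex-2-en-1-ol (C1 epimers) | C=CC1=CC(O)C(=C(C)C)C[C@]1(C)[C@@H](C)[C@@H](O[Si](C)(C)C(C)(C)C)/C=C/C
F2 | step 1 | (E)-but-2-en-1-ylbis(isopinocampheyl)borane derived from (−)-α-pinene | C/C=C/CB([C@H]1C[C@H]2C[C@@H]([C@@H]1C)C2(C)C)[C@H]1C[C@H]2C[C@@H]([C@@H]1C)C2(C)C
F3 | step 8 | ethyl 3-[(3R,4R,5S)-3,4-dimethyl-2-oxo-5-[(1E)-prop-1-en-1-yl]oxolan-3-yl]propanoate | O=C1O[C@@H](/C=C/C)[C@H](C)[C@@]1(C)CCC(=O)OCC
F4 | step 8 | ethyl 2-{[(3R,4R,5S)-3,4-dimethyl-2-oxo-5-[(1E)-prop-1-en-1-yl]oxolan-3-yl]methyl}-3-hydroxy-3-methylbutanoate (C2 epimers) | O=C1O[C@@H](/C=C/C)[C@H](C)[C@@]1(C)CC(C(=O)OCC)C(C)(C)O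
F5 | step 10 | (4R,5R,6S,7E)-4-(2,2-dibromoethenyl)-4,5-dimethyl-2-(propan-2-ylidene)non-7-ene-1,6-diol | BrC(Br)=C[C@](C)(CC(CO)=C(C)C)[C@@H](C)[C@@H](O)/C=C/C
F6 | step 20 | (4aR,5R,6S)-4a,5-dimethyl-2-oxo-3-(propan-2-ylidene)-2,3,4,4a,5,6-hexahydronaphthalen-6-yl 2-(diethoxyphosphoryl)acetate | CCOP(=O)(OCC)CC(=O)O[C@H]1C=CC2=CC(=O)C(=C(C)C)C[C@]2(C)[C@H]1C
F7 | step 20 | (2E,4S)-4-methylhex-2-enal | CC[C@H](C)/C=C/C=O
A1 | alternative 1 | 2-ethenyl-5,6-dimethylbicyclo[2.2.2]oct-5-en-2-ol (vinyl group syn to the ring alkene) | C=C[C@]1(O)C[C@H]2CC[C@@H]1C(C)=C2C
A2 | alternative 1 | cis-fused bicyclic trimethylsilyl enol ether (C8 enol ether, C3=C4 alkene, angular methyl on C5) | C1=C(C)[C@@]2(C)CC=C(O[Si](C)(C)C)C[C@H]2CC1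
A3 | alternative 2 | (2E)-2-methylbut-2-enal (tiglaldehyde) | C/C=C(\C)C=O
A4 | alternative 2 | (1E,3E)-1,4-bis[(tert-butyldimethylsilyl)oxy]buta-1,3-diene | CC(C)(C)[Si](C)(C)O/C=C/C=C/O[Si](C)(C)C(C)(C)C
A5 | alternative 2 | endo cyclohexene carbaldehyde adduct (C5 methyl and formyl, C3 and C10 silyloxy) | CC(C)(C)[Si](C)(C)O[C@@H]1C=C[C@H](O[Si](C)(C)C(C)(C)C)[C@](C)(C=O)[C@H]1C
A6 | alternative 3 | (2E,6E)-farnesyl diphosphate | CC(C)=CCC/C(C)=C/CC/C(C)=C/COP(=O)(O)OP(=O)(O)O
A7 | alternative 3 | (+)-aristolochene | C1CCC2=CC[C@H](C(C)=C)C[C@]2(C)[C@H]1C
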